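Time soon stops helping in Sunday's flask: product reads 71% at 6.00 h and 71% at 20.0 h, with substrate still at 31%. We ask where the new flask, with twice that charge, stands.

| flask | substrate | partner | initiator | remark | time |
|---|---|---|---|---|---|
| Sunday's | 1 M (in portions, 4) | 0.90 equiv | 0.5 mol% | run made earlier; portions every 1.0 h |  |
| flask | 2.0 M (in portions, 4) | 0.900 equiv | 0.5 mol% | the portions of substrate follow each other after 1.0 h, the first at the start | 15 h |

Sunday's run (percent of the substrate charged)

| time / h | product / % | substrate / % |
|---|---|---|
| 2.50 | 61 | 16 |
| 6.00 | 71 | 30 |
| 12.0 | 72 | 33 |
| 20.0 | 71 | 31 |

(standard deviation of a reading: 1.5 percentage points)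

- the numbers in the tables scatter with a standard deviation of 1.5 percentage points
- reactions considered so far: substrate + second chain carrier -> by-product + first chain carrier; substrate + initiating radical -> capped initiator + first chain carrier; 2 second chain carrier -> ended chains; initiator -> 2 initiating radical; partner + first chain carrier -> product + second chain carrier; partner -> decomposed reagent
- no earlier run changes the charge of initiator; that part of a forecast is a guess

- concentration of product at 15 h, in M
- concentration of substrate at 15 h, in M

We turn the settings by hand. Time first: 15 h is later than 6.00 h, and Sunday's readings from there on agree within the scatter of 1.5 percentage points, so we expect no gain from waiting. Partner next: each product takes one partner, so we read partner as the limiting reagent, and its equivalents stay at 0.900 equiv. But Sunday's plateau lies below that charge. So we define the survival share, the mean of Sunday's plateau readings of product divided by the partner charged there, and read it as 0.793.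

Then the charge. Partner's first-order decay takes the same fraction per hour at any concentration, so the share depends on how long partner waits. At 2.50 h Sunday's flask held 16% substrate, less than one portion of 25.0%, so we read the portions as pacing it, and their interval stays 1.0 h. We therefore hold the share and reckon c(product) = 1.43 M, leaving c(substrate) = 0.573 M.

The forecast says 1.46 M and 0.54 M, higher in product than our reckoning, holding that “Partner is therefore spent slightly faster on product”.

The flask gives 1.44 M and 0.557 M, so the forecast stands within its margins.

    substrate + second chain carrier → by-product + first chain carrier (k = 49000 /M/s)
    substrate + initiating radical → capped initiator + first chain carrier (k = 4.70 × 10⁵ /M/s)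
    2 second chain carrier → ended chains (k = 2.50 × 10⁸ /M/s)
    initiator → 2 initiating radical (k = 1.80 × 10⁻⁴ /min)
    partner + first chain carrier → product + second chain carrier (k = 8.00 × 10⁵ /M/s)
    partner → decomposed reagent (k = 0.00250 /min)

The flask's share is 0.800. Partner's half-life by decay alone, 4.6 h, is longer than the 1.38 h by which half the product step is done, and by 3.00 h decomposed reagent stands at 0.359 M. Carried to the neighbour flask with 1.2 M substrate, Sunday's share gives 0.856 M product, and that flask holds 0.851 M. Lowering the partner charge puts substrate above the forecast's 0.54 M: the neighbour flask with 0.540 equiv partner ends at 1.06 M substrate, its share being 0.869.

The earlier runs and the new flask stem from a simulated flask on assumed constants; noise was put on by code.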